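The constants used here stand for no real mixture.

Late in a run each product has cost one coupling partner and one starting material, so the ceiling is the smaller charge. That is the coupling partner, the limiting reagent, in zeta and delta, and the solid substrate in theta. As fractions of the solid charged, the ceilings are 50.0%, 75.0% and 100%. What counts is how far one minute gets towards them.

in all of them: solid substrate 0.20 mM; free catalyst 0.30 µM; time 1.0 min

| flask | coupling partner |
|---|---|
| zeta | 0.100 mM |
| delta | 0.150 mM |
| theta | 0.250 mM |

    coupling partner + free catalyst → catalyst intermediate A (k1 = 1.2 × 10⁵ M⁻¹ s⁻¹)
    catalyst intermediate A ⇌ released group + catalyst intermediate B (K2 = 1.7 × 10⁻⁴ M, k2 = 120 s⁻¹)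
    starting material + catalyst intermediate B → catalyst intermediate C (k3 = 7.5 × 10⁵ M⁻¹ s⁻¹)
    catalyst intermediate C → free catalyst + product (k4 = 450 s⁻¹)
    solid substrate ⇌ starting material, rate k5*(cs5 - [starting material]) while solid is left; crystals form when [starting material] > cs5 (cs5 = 0.094 mM, k5 = 0.060 s⁻¹)

- amount of product at the end, in percent of the solid substrate charged for zeta, delta, theta, in this order
- the course of these numbers from the first flask to the last (rises, then falls / falls, then rises / hardly changes / rises all the way / falls all the way)

- as a solid, counted per litre of solution: solid substrate
- at the start none of the solid substrate is in solution
- "hardly changes" means that all values lie within two and a half points (for a concentration: within two and a half percent of the largest)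
- run time (zeta): 1.0 min

I follow one rate, the capture of coupling partner by free catalyst in step 1. At the start the catalyst is wholly free, and the partner falls pseudo-first-order at 0.0360 s⁻¹, a half-life of 0.32 min in zeta. I reckon with two things that slow this rate. The first is the partner's own fall, which the exponential carries. The second is the catalyst's absence from the free form. After each capture it waits 8.33 ms in step 2, 14.2 ms in step 3 with the starting material at its solubility, 47.0% of the solid charged, and 2.22 ms in step 4. Together these make 24.7 ms, the hold-up time: the time a captured catalyst stays away from the free form, with the return through the released group ignored.

Between captures the catalyst waits one over the capture frequency, so its free share at the full partner charge is 77.1% in zeta, 69.2% in delta and 57.4% in theta. I hold each share fixed over the run as a deliberate simplification, and the rate then integrates to an exponential. My fraction of partner left after 1.0 min comes to 18.9% in zeta, 22.4% in delta and 28.9% in theta. My product as a fraction of the solid is therefore 40.5%, 58.2% and 88.8% in the same order, a steady rise, with theta below its ceiling.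

The forecast gives 40%, 56% and 76%, rises all the way, in its words “the yield keeps rising but stays below full conversion”, and its theta figure is lower than mine.

The flask gives 40.2%, 55.9% and 76.1%, rises all the way. At the end of theta the starting material stands at 23.9% of the solid charged, less than the solubility my hold-up time assumed. With that end reading held over the whole run in its step 3 wait, the hold-up time for theta becomes 38.4 ms, the free share 46.4%, and my partner left 36.7%; at the end theta holds 39% of its partner charge.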